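**Strategy.** Ring A is closed last, through C2–C3. The plan exploits two features: C3 (carbinol) and C19 (ester) are both carboxyl-level carbons on quaternary C4, so ring A's C3–C4–C19 unit is a latent methylmalonate, and C2 ends a two-carbon arm on quaternary C10. A ring B cyclohexane carrying the C8 methylene, the complete C9 side chain, an iodoethyl arm on C10 and a dimethyl methylmalonyl group on C5 is treated with t-BuLi. Iodine–lithium exchange reverses the polarity of C2, and the carbanion acylates one of the two diastereotopic esters, which closes ring A as a trans-decalin and fixes the C4 quaternary centre in one operation. Hydride reduction then sets C3.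

Key step: step 11

Remarks:
- Locants C1–C20 are those of the labdane skeleton of the target and are used for all intermediates (ring B = C5–C10).
- Assumption: the (S,S)-enantiomer of the diphosphine ligand in step 1 is taken to give the (R)-configured product 3, by analogy with malonate alkylation of cyclohexenyl acetate; if the sense is opposite, the (R,R)-ligand is used.
- Compounds 1, 2, 8 and 10 are catalogue chemicals.

Step 1
Reactants: 1 rac-cyclohex-2-en-1-yl acetate; 2 dimethyl methylmalonate
Product: 3 dimethyl 2-[(1R)-cyclohex-2-en-1-yl]-2-methylpropanedioate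
Conditions: NaH, (n-C6H13)4NBr, [Pd(C3H5)Cl]2 (2.5 mol %), (S,S)-1,2-bis[(2-diphenylphosphinobenzoyl)amino]cyclohexane (7.5 mol %), CH2Cl2, 0 °C to rt
Reagents that add atoms: none
Why: Tsuji–Trost asymmetric allylic alkylation, in which both enantiomers of 1 converge on one meso allyl–palladium species and the chiral diphosphine steers the tertiary malonate anion to one enantiotopic allyl terminus, setting C5.

Step 2
Reactants: 3 dimethyl 2-[(1R)-cyclohex-2-en-1-yl]-2-methylpropanedioate
Product: 4 dimethyl 2-methyl-2-[(1R)-4-oxocyclohex-2-en-1-yl]propanedioate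
Conditions: t-BuOOH (5 equiv), Rh2(cap)4 (1 mol %; cap = caprolactamate), K2CO3, CH2Cl2, rt
Reagents that add atoms: tert-butyl hydroperoxide CC(C)(C)OO
Why: Radical allylic C–H oxidation, in which hydrogen abstraction should occur at the open C8 methylene (the tertiary allylic C5–H is shielded by the quaternary malonyl carbon) and oxygenation at that remote terminus gives the 4-substituted enone.

Step 3
Reactants: 4 dimethyl 2-methyl-2-[(1R)-4-oxocyclohex-2-en-1-yl]propanedioate
Product: 5 dimethyl 2-methyl-2-[(1R,2S)-2-methyl-4-(trimethylsilyloxy)cyclohex-3-en-1-yl]propanedioate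
Conditions: MeMgBr, CuBr·SMe2 (10 mol %), Me3SiCl, THF, −78 °C; Et3N
Reagents that add atoms: methylmagnesium bromide C[Mg]Br; chlorotrimethylsilane C[Si](C)(C)Cl
Why: Copper-catalysed conjugate addition with silyl trapping brings in the C10 methyl anti to the malonyl group (this centre is erased in step 4) and holds the enolate as the C8–C9 silyl enol ether.

Step 4
Reactants: 5 dimethyl 2-methyl-2-[(1R,2S)-2-methyl-4-(trimethylsilyloxy)cyclohex-3-en-1-yl]propanedioate
Product: 6 dimethyl 2-methyl-2-[(1R)-2-methyl-4-oxocyclohex-2-en-1-yl]propanedioate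
Conditions: Pd(OAc)2 (10 mol %), O2 (1 atm), DMSO, rt
Reagents that add atoms: none
Why: Saegusa–Ito oxidation, in which the palladium enolate at C9 can eliminate a β-hydride only from C10, giving the 3-methyl enone regiospecifically.

Step 5
Reactants: 6 dimethyl 2-methyl-2-[(1R)-2-methyl-4-oxocyclohex-2-en-1-yl]propanedioate
Product: 7 dimethyl 2-[(1R,2S)-2-ethenyl-2-methyl-4-(trimethylsilyloxy)cyclohex-3-en-1-yl]-2-methylpropanedioate
Conditions: CH2=CHMgBr, CuBr·SMe2 (20 mol %), Me3SiCl, HMPA, THF, −78 to −40 °C; Et3N
Reagents that add atoms: vinylmagnesium bromide C=C[Mg]Br; chlorotrimethylsilane C[Si](C)(C)Cl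
Why: Silyl-chloride-accelerated copper-catalysed conjugate addition creates the C10 quaternary centre, since A(1,2) strain with the C10 methyl holds the C5 malonyl group pseudoaxial and vinyl adds axially on the opposite face (vinyl trans to malonyl), the enolate being trapped regiospecifically at C8–C9.

Step 6
Reactants: 7 dimethyl 2-[(1R,2S)-2-ethenyl-2-methyl-4-(trimethylsilyloxy)cyclohex-3-en-1-yl]-2-methylpropanedioate; 8 methyl vinyl ketone
Product: 9 ring B diketone (C8 ketone and 3-oxobutyl chain on C9; both C9 epimers)
Conditions: TiCl4, CH2Cl2, −78 °C; aq. NaHCO3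
Reagents that add atoms: none
Why: Mukaiyama–Michael addition of the regiodefined silyl enol ether joins C9 to C11 and brings in C11, C12, C13 and C16; the C9 configuration is not relied on here and is set in step 7.

Step 7
Reactants: 9 ring B diketone; 10 trimethyl phosphonoacetate
Product: 12 ring B keto enoate (C9 side chain cis to the C10 methyl; E-enoate), via C9-epimeric keto enoate 11 (not isolated)
Conditions: NaH, THF, 0 °C to rt; then MeOH, rt (NaOMe from excess NaH); chromatography
Reagents that add atoms: none
Why: Horner–Wadsworth–Emmons olefination should occur at the open C13 methyl ketone and not at the flanked C8 ketone, with the stabilised phosphonate favouring the E-enoate (any Z isomer is separated), and methoxide then equilibrates the epimerisable C9 to the epimer with the equatorial side chain, since the axial alternative costs two syn-axial contacts.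

Step 8
Reactants: 12 ring B keto enoate
Product: 13 ring B triene triester (C8 exocyclic methylene)
Conditions: Ph3PCH3Br, KN(SiMe3)2, THF, 0 to 50 °C
Reagents that add atoms: methyltriphenylphosphonium bromide C[P+](c1ccccc1)(c1ccccc1)c1ccccc1.[Br-]
Why: Wittig methylenation of the only ketone installs C17, the non-stabilised ylide leaving the three esters untouched and C9 already holding its thermodynamic configuration.

Step 9
Reactants: 13 ring B triene triester
Product: 15 primary alcohol (hydroxyl on C2), via C2 pinacol boronate 14 (not isolated)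
Conditions: pinacolborane, [Ir(cod)Cl]2 (2.5 mol %), Ph2PCH2PPh2 (5 mol %), CH2Cl2, rt; then H2O2, NaOH, THF/H2O, 0 °C
Reagents that add atoms: pinacolborane CC1(C)OBOC1(C)C; hydrogen peroxide OO
Why: Iridium-catalysed anti-Markovnikov hydroboration should select the monosubstituted vinyl group over the 1,1-disubstituted C8 methylene and the trisubstituted enoate, and oxidation with retention places the hydroxyl on C2.

Step 10
Reactants: 15 primary alcohol
Product: 16 primary iodide (iodine on C2)
Conditions: PPh3, I2, imidazole, CH2Cl2, 0 °C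
Reagents that add atoms: iodine II
Why: Appel iodination converts the unhindered primary alcohol into the iodide by SN2 displacement of the oxyphosphonium group without affecting alkenes or esters.

Step 11
Reactants: 16 primary iodide
Product: 19 dimethyl 3-oxolabda-8(17),13E-diene-15,19-dioate, via C2 alkyllithium 17 (not isolated), via lithium hemiketal 18 (not isolated)
Conditions: t-BuLi (2.1 equiv), pentane/Et2O (3:2), −100 °C, then to −20 °C; aq. NH4Cl
Reagents that add atoms: tert-butyllithium [Li]C(C)(C)C (its lithium is carried in 17 and 18 only)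
Why: Iodine–lithium exchange, which is faster at −100 °C than addition of t-BuLi to any carbonyl group, turns 16 into the C2 alkyllithium 17, which adds to one of the two diastereotopic ester carbonyls on C4 to give hemiketal 18, and loss of LiOMe leaves the C3 ketone. The closest known reaction type is the halogen–lithium-exchange-initiated anionic cyclisation (Parham-type intramolecular nucleophilic acyl substitution) of ω-iodo esters to cycloalkanones. Ring A closes in the 6-exo-trig mode at the ester carbonyl through a chair in which the C10 arm and the C5 malonyl group are both equatorial on ring B, so only the trans-decalin can form. The new stereocentre is the C4 quaternary carbon, controlled by that chair: of the two groups left on C4 the flat ester takes the axial site syn to the axial C10 methyl and the methyl the equatorial site, because an axial methyl would meet the C10 methyl in a 1,3-diaxial contact, so the axial ester becomes C19 (β) and the attacked one becomes C3. The step needs this diastereotopic-group selection and chemoselectivity for the malonate over the remote enoate, which the six-membered intramolecular transition state secures, while the C8 methylene is inert to the alkyllithium at low temperature.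

Step 12
Reactants: 19 dimethyl 3-oxolabda-8(17),13E-diene-15,19-dioate
Product: 21 methyl 3α,15-dihydroxylabda-8(17),13E-dien-19-oate, via 3α-hydroxy diester 20 (not isolated)
Conditions: K[HB(s-Bu)3] (1.2 equiv), THF, −78 °C; then i-Bu2AlH (3 equiv), −78 to −40 °C; aq. potassium sodium tartrate, then NaOH/H2O2
Reagents that add atoms: none
Why: The bulky trialkylborohydride should attack the C3 ketone along the equatorial trajectory (the axial one is blocked by the axial hydrogens on C1 and C5) to give the axial 3α-alcohol, and i-Bu2AlH then reduces only the unhindered conjugated C15 ester to the allylic alcohol, the axial neopentyl C19 ester being inert at −78 °C (chemoselective ester reduction).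

Step 13
Reactants: 21 methyl 3α,15-dihydroxylabda-8(17),13E-dien-19-oate
Product: 22 methyl 3α,15-diacetoxylabda-8(17),13E-dien-19-oate
Conditions: Ac2O, DMAP, pyridine, 40 °C
Reagents that add atoms: acetic anhydride CC(=O)OC(C)=O
Why: DMAP-catalysed acylation esterifies both the primary allylic hydroxyl and the hindered axial C3 hydroxyl.

Step 14
Reactants: 22 methyl 3α,15-diacetoxylabda-8(17),13E-dien-19-oate
Product: 23 methyl 3α-acetoxy-15-hydroxylabda-8(17),13E-dien-19-oate (target)
Conditions: K2CO3 (0.3 equiv), MeOH, 0 °C
Reagents that add atoms: none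
Why: Base-catalysed methanolysis (transesterification) should remove the unhindered primary allylic acetate much faster than the axial C3 acetate flanked by quaternary C4, and leaves the C19 methyl ester unchanged.

**Compound list**

1 | rac-cyclohex-2-en-1-yl acetate | CC(=O)OC1C=CCCC1 | starting material
2 | dimethyl methylmalonate | COC(=O)C(C)C(=O)OC | starting material
3 | dimethyl 2-[(1R)-cyclohex-2-en-1-yl]-2-methylpropanedioate | C1CC[C@@H](C(C)(C(=O)OC)C(=O)OC)C=C1 | intermediate
4 | dimethyl 2-methyl-2-[(1R)-4-oxocyclohex-2-en-1-yl]propanedioate | O=C1CC[C@@H](C(C)(C(=O)OC)C(=O)OC)C=C1 | intermediate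
5 | dimethyl 2-methyl-2-[(1R,2S)-2-methyl-4-(trimethylsilyloxy)cyclohex-3-en-1-yl]propanedioate (methyl trans to malonyl) | C[Si](C)(C)OC1CC[C@@H](C(C)(C(=O)OC)C(=O)OC)[C@H](C)C=1 | intermediate
6 | dimethyl 2-methyl-2-[(1R)-2-methyl-4-oxocyclohex-2-en-1-yl]propanedioate | O=C1CC[C@@H](C(C)(C(=O)OC)C(=O)OC)C(C)=C1 | intermediate
7 | dimethyl 2-[(1R,2S)-2-ethenyl-2-methyl-4-(trimethylsilyloxy)cyclohex-3-en-1-yl]-2-methylpropanedioate (vinyl trans to malonyl) | C[Si](C)(C)OC1CC[C@@H](C(C)(C(=O)OC)C(=O)OC)[C@](C)(C=C)C=1 | intermediate
8 | methyl vinyl ketone (but-3-en-2-one) | CC(=O)C=C | starting material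
9 | ring B diketone: cyclohexanone (C8=O) with dimethyl methylmalonyl on C5, methyl and vinyl on C10 (vinyl trans to malonyl), 3-oxobutyl on C9 (both C9 epimers) | O=C1CC[C@@H](C(C)(C(=O)OC)C(=O)OC)[C@](C)(C=C)C1CCC(C)=O | intermediate
10 | trimethyl phosphonoacetate | COC(=O)CP(=O)(OC)OC | starting material
11 | C9-epimeric keto enoate: as 9, with the C9 chain now (E)-CH2CH2C(CH3)=CHCO2CH3 | O=C1CC[C@@H](C(C)(C(=O)OC)C(=O)OC)[C@](C)(C=C)C1CC/C(C)=C/C(=O)OC | intermediate (not isolated)
12 | ring B keto enoate, single C9 epimer (side chain cis to the C10 methyl, trans to vinyl) | O=C1CC[C@@H](C(C)(C(=O)OC)C(=O)OC)[C@](C)(C=C)[C@H]1CC/C(C)=C/C(=O)OC | intermediate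
13 | ring B triene triester: as 12 with C8 exocyclic methylene | C=C1CC[C@@H](C(C)(C(=O)OC)C(=O)OC)[C@](C)(C=C)[C@H]1CC/C(C)=C/C(=O)OC | intermediate
14 | C2 pinacol boronate: as 13 with the vinyl group converted into CH2CH2B(pin) | C=C1CC[C@@H](C(C)(C(=O)OC)C(=O)OC)[C@](C)(CCB2OC(C)(C)C(C)(C)O2)[C@H]1CC/C(C)=C/C(=O)OC | intermediate (not isolated)
15 | primary alcohol: C10 arm CH2CH2OH | C=C1CC[C@@H](C(C)(C(=O)OC)C(=O)OC)[C@](C)(CCO)[C@H]1CC/C(C)=C/C(=O)OC | intermediate
16 | primary iodide: C10 arm CH2CH2I | C=C1CC[C@@H](C(C)(C(=O)OC)C(=O)OC)[C@](C)(CCI)[C@H]1CC/C(C)=C/C(=O)OC | intermediate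
17 | C2 alkyllithium: C10 arm CH2CH2Li | C=C1CC[C@@H](C(C)(C(=O)OC)C(=O)OC)[C@](C)(CC[Li])[C@H]1CC/C(C)=C/C(=O)OC | intermediate (not isolated)
18 | lithium hemiketal: ring A closed, C3 bearing OLi and OCH3 | C=C1CC[C@@H]2[C@](C)(CCC(O[Li])(OC)[C@]2(C)C(=O)OC)[C@H]1CC/C(C)=C/C(=O)OC | intermediate (not isolated)
19 | dimethyl 3-oxolabda-8(17),13E-diene-15,19-dioate (trans-decalin; 4α-CH3, 4β-CO2CH3) | C=C1CC[C@@H]2[C@](C)(CCC(=O)[C@]2(C)C(=O)OC)[C@H]1CC/C(C)=C/C(=O)OC | intermediate
20 | dimethyl 3α-hydroxylabda-8(17),13E-diene-15,19-dioate (present as its alkoxide until work-up) | C=C1CC[C@@H]2[C@](C)(CC[C@@H](O)[C@]2(C)C(=O)OC)[C@H]1CC/C(C)=C/C(=O)OC | intermediate (not isolated)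
21 | methyl 3α,15-dihydroxylabda-8(17),13E-dien-19-oate | C=C1CC[C@@H]2[C@](C)(CC[C@@H](O)[C@]2(C)C(=O)OC)[C@H]1CC/C(C)=C/CO | intermediate
22 | methyl 3α,15-diacetoxylabda-8(17),13E-dien-19-oate | C=C1CC[C@@H]2[C@](C)(CC[C@@H](OC(C)=O)[C@]2(C)C(=O)OC)[C@H]1CC/C(C)=C/COC(C)=O | intermediate
23 | methyl 3α-acetoxy-15-hydroxylabda-8(17),13E-dien-19-oate (5α-H, 9α-H, 10β-CH3, 4α-CH3, 4β-CO2CH3) | C=C1CC[C@@H]2[C@](C)(CC[C@@H](OC(C)=O)[C@]2(C)C(=O)OC)[C@H]1CC/C(C)=C/CO | target

**Totals.** Total step count: 14. Longest linear sequence: 14 steps (from 1; the route is fully linear).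

**Steps most likely to fail**

1. Step 11 (key step). What may go wrong: t-BuLi or the new alkyllithium attacks the conjugated ester or other ester groups in competition with ring closure, or the two diastereotopic esters are not discriminated well. Fallback, from 16 back to 19: the iodide is displaced with PhSO2Na in DMF to give the C2 phenyl sulfone F1. t-BuOK in THF then closes ring A by a Dieckmann-type acylation of the sulfonyl-stabilised C2 carbanion on one malonate ester. This closure is reversible, so the chair with the axial ester should prevail, and the product is drained as the enolate of the β-keto sulfone F2. Reductive desulfonylation with aluminium amalgam Al(Hg) in aqueous THF returns keto diester 19.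

2. Step 5. What may go wrong: the organocopper reagent fails to engage the congested β-carbon next to the malonyl-bearing C5, leaving enone or giving 1,2-addition. Fallback, from 6 back to 13: the two-carbon arm is delivered as a linear, sterically undemanding alkyne. Me3SiC≡CZnBr with t-BuMe2SiOTf in Et2O/THF at −40 °C (silyl-triflate-promoted conjugate alkynylation, anti to the malonyl group) should give the alkynyl silyl enol ether F3. TiCl4-mediated Mukaiyama–Michael addition to 8 gives the alkynyl diketone F4. Horner–Wadsworth–Emmons olefination with 10 and NaH, followed by NaOMe/MeOH (C9 equilibration and loss of the alkynyl silyl group), gives the ethynyl keto enoate F5. Wittig methylenation gives the enyne triester F6, and semi-hydrogenation of the terminal alkyne (H2, Pd/CaCO3 poisoned with Pb(OAc)2, quinoline) gives 13.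

3. Step 6. What may go wrong: sluggish C–C bond formation at the neopentyl-type C9, with protodesilylation of the enol ether and polymerisation of the enone. Fallback, from 7 back to 9: MeLi (THF, 0 °C) cleaves the silyl enol ether to the regiodefined lithium enolate. This is alkylated at C9 with the reactive allylic iodide (E)-1-iodo-3-(trimethylsilyl)but-2-ene F7, a vinylsilane equivalent of methyl vinyl ketone, to give the vinylsilane ketone F8. mCPBA should epoxidise the electron-rich vinylsilane in preference to the monosubstituted vinyl group, giving the epoxysilane F9. Aqueous acid (H2SO4, MeOH) then unmasks the methyl ketone and returns diketone 9.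

**Further compounds**

F1 | step 11 | C2 phenyl sulfone: as 16 with CH2CH2SO2Ph on C10 | C=C1CC[C@@H](C(C)(C(=O)OC)C(=O)OC)[C@](C)(CCS(=O)(=O)c2ccccc2)[C@H]1CC/C(C)=C/C(=O)OC
F2 | step 11 | β-keto sulfone: as 19 with PhSO2 on C2 (C2 epimers or enolate) | C=C1CC[C@@H]2[C@](C)(CC(S(=O)(=O)c3ccccc3)C(=O)[C@]2(C)C(=O)OC)[C@H]1CC/C(C)=C/C(=O)OC
F3 | step 5 | alkynyl silyl enol ether: as 7 with C≡CSiMe3 in place of vinyl and OSiMe2t-Bu on C8 | CC(C)(C)[Si](C)(C)OC1CC[C@@H](C(C)(C(=O)OC)C(=O)OC)[C@](C)(C#C[Si](C)(C)C)C=1
F4 | step 5 | alkynyl diketone: as 9 with C≡CSiMe3 in place of vinyl | O=C1CC[C@@H](C(C)(C(=O)OC)C(=O)OC)[C@](C)(C#C[Si](C)(C)C)C1CCC(C)=O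
F5 | step 5 | ethynyl keto enoate: as 12 with C≡CH in place of vinyl | O=C1CC[C@@H](C(C)(C(=O)OC)C(=O)OC)[C@](C)(C#C)[C@H]1CC/C(C)=C/C(=O)OC
F6 | step 5 | enyne triester: as 13 with C≡CH in place of vinyl | C=C1CC[C@@H](C(C)(C(=O)OC)C(=O)OC)[C@](C)(C#C)[C@H]1CC/C(C)=C/C(=O)OC
F7 | step 6 | (E)-1-iodo-3-(trimethylsilyl)but-2-ene | C[Si](C)(C)/C(C)=C/CI
F8 | step 6 | vinylsilane ketone: as 9 with CH2CH=C(SiMe3)CH3 on C9 (both C9 epimers) | O=C1CC[C@@H](C(C)(C(=O)OC)C(=O)OC)[C@](C)(C=C)C1C/C=C(/[Si](C)(C)C)C
F9 | step 6 | epoxysilane: epoxide of the vinylsilane in F8 (stereoisomer mixture) | O=C1CC[C@@H](C(C)(C(=O)OC)C(=O)OC)[C@](C)(C=C)C1CC2OC2(C)[Si](C)(C)C
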